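## The problem

The target 20 is a benzophenone: a fully substituted phloroglucinol ring A is joined through one carbonyl carbon (C7) to a 3-hydroxyphenyl ring B. There is no ring fusion and no stereocentre. The difficulty is ring A, where C1 carries the aroyl group, C2 and C6 hydroxyls, C3 and C5 3-methylbut-2-enyl (prenyl) groups, and C4 the only methyl ether among three ring oxygens. Direct prenylation of an aroylphloroglucinol is hard to hold at this pattern, because carbon and oxygen alkylation and mono-, bis- and geminal substitution compete. The fragile parts are the two prenyl groups next to free phenols, which close to chromans or add HX under Brønsted or Lewis acid and do not survive hydrogenation, and the electron-rich ring, which oxidises in air as its phenoxide. One methyl group must go onto the C4 oxygen and not onto C2, C6 or the ring B phenol. The feature used here is the mirror plane of ring A through C1 and C4: C3–C4–C5 with its two prenyl groups is the skeleton of a symmetric ketone (C4 the carbonyl carbon), and C2–C1–C6 is a malonyl unit whose central carbon later takes the aroyl group.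

## Retrosynthesis

From 20 the ring B phenol is covered as its triisopropylsilyl ether 19, and the O–CH3 bond at C4 is then cut to give the triphenol 18. The silyl group stays on ring B through the methylation so that only ring A hydroxyls compete. Of these, the C4 hydroxyl is para to the carbonyl, the most acidic, and the only one not held in the hydrogen-bonded chelate with the ketone. Differentiating the three oxygens earlier is less attractive, because before the ketone is present only a modest steric difference separates them. The forward step must stop at one methyl group and must not alkylate ring carbon.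

The triphenol 18 comes from the tris(methoxymethyl) ether 17 by acetal cleavage. Cutting the C1–C7 bond of 17 gives the aryllithium 16, made from 13, and the ester 15. The neighbouring cut, a Friedel–Crafts aroylation of the free triol 12, would be shorter, but it would expose two o-prenylphenols and two trisubstituted alkenes to a Lewis acid and an acylium ion. Making ring A the nucleophile avoids acid altogether. 13 has one ring hydrogen, and it lies between two methoxymethoxy groups, so the site of lithiation is fixed. The forward step needs clean mono-addition to the ester. 15 is one silylation from commercial 14.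

13 is the tris(methoxymethyl) ether of 12 (three O–C bonds cut). This group directs the lithiation, survives n-BuLi, and is removed by acetal exchange under conditions in routine use for prenylated phenols.

Ring A of 12 is opened at C2–C3 and C5–C6. This gives the symmetric enol ether 8, which already carries both prenyl groups on its α-carbons, and malonyl dichloride 9 as the C2–C1–C6 unit; the acyclic acid chloride 10 and the trione 11 lie on the way. Cutting the two prenyl–ring bonds instead would mean C-prenylating a preformed phloroglucinol, with the selectivity problems named above. Building the ring from a ketone that already holds the prenyl groups fixes their positions and leaves exactly one unsubstituted carbon, C1, for the aroylation. An acyclic C14 enol ether and a commercial three-carbon bis-electrophile replace a pentasubstituted arene. The forward reaction must acylate carbon twice and must not close through oxygen to a pyrone.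

8 is traced through its dimethyl ketal 7 to the ketone 6. A methyl enol ether is preferred to the free ketone or a silyl enol ether because the O-methyl group stays in place during both acylations, so the oxygen cannot lactonise before the carbocycle has formed.

The two Cα–CH2 bonds of 6 are cut after formally adding an ester group to each α-carbon. This gives the diester 4, with the diacid 5 as the species that decarboxylates. The prenyl groups of 4 are removed one at a time: the first cut leads to the mono-prenyl keto diester 3 and prenyl bromide 2, the second to dimethyl 3-oxopentanedioate 1 and a second portion of 2. 1 supplies C3–C4–C5 with both flanks activated alike, and after the first alkylation the untouched methylene is the more acidic site, so α,α'-dialkylation is its normal behaviour. Two separate alkylations, each with one equivalent of 2, are preferred to a single pot because 3 can be freed of any geminal by-product before the second group goes on. The forward steps need one prenyl group per α-carbon and an ester removal that leaves the alkenes intact.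

## Roads not taken

Alternative 1: Here the C1–C7 and C2–O bonds of ring A are cut together. The aryne released by CsF from 3,5-dimethoxy-2-(trimethylsilyl)phenyl trifluoromethanesulfonate A2 inserts into the C–O bond of 3-(benzyloxy)benzoic acid A3 and gives [3-(benzyloxy)phenyl](2-hydroxy-4,6-dimethoxyphenyl)methanone A1.
- Merits: the diaryl ketone and its ortho phenol form in one mild, convergent step without a Lewis acid, and the methoxy group next to the aryne bond fixes the regiochemistry. As a way to make the ketone, this step is better precedented and gentler than the ring synthesis chosen here.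
- Weak points: A1 carries a methyl group on the C6 oxygen that must be removed while the C4 methyl ether stays. With the C2 hydroxyl already chelated to the carbonyl, chelation-directed cleavage of the second ortho ether has lost its handle. Both prenyl groups would still have to be introduced by electrophilic C-prenylation at C3 and C5, which is the least controllable operation in this family. The benzyl ether could not be removed by hydrogenolysis once the prenyl groups are present.
- Comparison: the chosen plan is longer and its key step is less certain, but the prenyl positions are fixed by the skeleton and no late C-prenylation is needed.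

Alternative 2: Here the two CH2–CH bonds of the prenyl groups are cut. The bis(trimethylammoniomethyl) diphenol A5 (as its diiodide) is treated with excess 2-methylprop-1-enylmagnesium bromide A6 and catalytic CuI. Two ortho-quinone methides form in turn and each takes the alkenyl group at its exocyclic carbon, giving the ring B tert-butyldimethylsilyl ether A4 of the target.
- Merits: the acid-sensitive alkenes arrive last, carbon–carbon bond formation is confined to C3 and C5 with no O-alkylation or geminal substitution, the core can be made by robust classical acylation before any prenyl group exists, and A4 is one desilylation from 20. This endgame is shorter than the one proposed, and the route would probably be shorter overall.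
- Weak points: A5 requires a double aminomethylation and an N-quaternisation that must spare three phenols. The second quinone methide must form from a ring made more electron-rich by the first alkenylation. An excess of Grignard reagent meets a benzophenone carbonyl protected only by its magnesium phenoxide chelate.
- Comparison: the chosen plan uses only polar steps of established type around its key step, never exposes the ketone to an organometallic in excess, and builds the fully substituted ring in one operation.

Alternative 3: Here ring A is assembled by a Danheiser benzannulation. Heating 3-ethoxy-4-(3-methylbut-2-enyl)cyclobut-2-en-1-one A8 with the siloxyalkyne triisopropyl[(5-methylhex-4-en-1-yn-1-yl)oxy]silane A9 sets off ring opening, ketene–alkyne addition, a second ring opening and a 6π closure, giving 3-ethoxy-2,6-bis(3-methylbut-2-enyl)-5-(triisopropylsilyloxy)phenol A7.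
- Merits: the reaction is regiospecific, and the three ring A oxygens are differentiated from the start as a free hydroxyl at C4 between the prenyl groups, a silyl ether and an ethyl ether. Methylation at C4 would therefore be unambiguous, which is better than the acidity-controlled methylation of 18 that the chosen plan relies on.
- Weak points: A8 and A9 each need a multi-step preparation. The ethyl ether must later be cleaved next to two prenyl groups, for which no mild reagent is at hand. The aroyl group still has to be put on the one free ring carbon, so the endgame is no shorter.
- Comparison: the chosen plan starts from cheap commercial materials, has no alkyl ether to cleave, and places its one selectivity question on a well-understood acidity difference.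

Key step: step 6

Assumption: in the key step the O-methyl group of the enol ether is taken to leave as chloromethane once the ring has closed, as in the cyclisations of 1-methoxycycloalkenes with malonyl dichloride, so that the free triol 12 is the product.

## Route

Step 1
Reactants: 1 dimethyl 3-oxopentanedioate; 2 prenyl bromide (1-bromo-3-methylbut-2-ene)
Product: 3 dimethyl 2-(3-methylbut-2-enyl)-3-oxopentanedioate (racemic)
Conditions: 1 (1.2 equiv), NaH (1.0 equiv), THF, 0 °C; then 2 (1.0 equiv), 0 °C → rt
Reagents that add atoms: none
Why: C-alkylation of a β-keto ester enolate (acetoacetic ester type); SN2 at the primary allylic bromide outruns O-alkylation, and the slight excess of the inexpensive keto diester with only one equivalent of base keeps a second prenyl group off the same molecule. The stereocentre formed is erased in step 3.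

Step 2
Reactants: 3 dimethyl 2-(3-methylbut-2-enyl)-3-oxopentanedioate; 2 prenyl bromide (1-bromo-3-methylbut-2-ene)
Product: 4 dimethyl 2,4-bis(3-methylbut-2-enyl)-3-oxopentanedioate (mixture of diastereomers)
Conditions: NaH (1.05 equiv), THF, 0 °C; then 2 (1.05 equiv), 0 °C → rt
Reagents that add atoms: none
Why: Second β-keto ester alkylation; in 3 the unsubstituted α'-methylene is more acidic and less hindered than the already alkylated α-CH, so the enolate forms and reacts on the other flank and the α,α'-dialkylated keto diester should result, not the geminal isomer. Both stereocentres are erased in step 3.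

Step 3
Reactants: 4 dimethyl 2,4-bis(3-methylbut-2-enyl)-3-oxopentanedioate
Product: 6 2,10-dimethylundeca-2,9-dien-6-one, via keto diacid 5 (not isolated)
Conditions: NaOH (2 M aq.), MeOH, rt; then HCl to pH 3, 45 °C
Reagents that add atoms: none
Why: Ketonic hydrolysis of a β-keto ester: dilute hydroxide at room temperature saponifies both esters in preference to retro-Claisen cleavage, and the 3-oxoglutaric acid 5 released on acidification should lose two molecules of CO2 through the usual cyclic transition state; acid this dilute should neither hydrate nor cyclise the trisubstituted alkenes.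

Step 4
Reactants: 6 2,10-dimethylundeca-2,9-dien-6-one
Product: 7 6,6-dimethoxy-2,10-dimethylundeca-2,9-diene
Conditions: HC(OMe)3, MeOH, TsOH·H2O (cat.), rt; Et3N quench
Reagents that add atoms: trimethyl orthoformate, COC(OC)OC; methanol, CO
Why: Acid-catalysed ketalisation driven by the orthoformate as water scavenger; an unhindered dialkyl ketone reacts at room temperature, where a catalytic sulfonic acid should leave the prenyl alkenes untouched.

Step 5
Reactants: 7 6,6-dimethoxy-2,10-dimethylundeca-2,9-diene
Product: 8 6-methoxy-2,10-dimethylundeca-2,5,9-triene (E/Z mixture at the enol ether; both serve)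
Conditions: TMSOTf, iPr2NEt, CH2Cl2, −20 °C → rt; basic work-up
Reagents that add atoms: none
Why: Silyl-triflate-promoted elimination of methanol from a dimethyl ketal: TMSOTf ionises one methoxy group and the hindered amine removes an α-proton from the oxocarbenium ion; the ketone is symmetric, so only the double-bond geometry is open and it is lost in step 6.

Step 6
Reactants: 8 6-methoxy-2,10-dimethylundeca-2,5,9-triene; 9 malonyl dichloride
Product: 12 2,4-bis(3-methylbut-2-enyl)benzene-1,3,5-triol, via acyclic acid chloride 10 (not isolated), via cyclohexane-1,3,5-trione 11 (not isolated)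
Conditions: 9 (1.1 equiv), Et2O, −20 °C, 24 h, then → rt; ice-water quench under Ar
Reagents that add atoms: none
Why: This is an Effenberger cyclisation, a twofold C-acylation of a ketone enol ether by malonyl dichloride; the closest known cases are cycloalkanone methyl enol ethers, which give bridged cyclohexane-1,3,5-triones and, where the bridge allows enolisation, their phloroglucinol tautomers. The β-carbon of 8 attacks one acyl chloride (bond C2–C3), and the oxocarbenium ion loses the proton of the other α-carbon to give the transposed enol ether 10, whose oxygen is still capped by methyl and so cannot lactonise. 10 then closes on the second acyl chloride by a 6-(enol-endo)-exo-trig C-acylation (bond C5–C6), which completes ring A. Chloride removes the O-methyl group as chloromethane, and the trione 11 enolises to the aromatic triol 12, which makes the sequence irreversible. No stereocentre is created. The selectivity needed is carbon against oxygen acylation in the ring closure (phloroglucinol against 4-hydroxy-2-pyrone); the retained methyl ether, the low temperature and the aromatic driving force should secure it, and the symmetry of 6 removes any question of regiochemistry. Ether at −20 °C tempers the HCl released, which should protect the prenyl groups from hydrochlorination and chroman closure.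

Step 7
Reactants: 12 2,4-bis(3-methylbut-2-enyl)benzene-1,3,5-triol
Product: 13 1,3,5-tris(methoxymethoxy)-2,4-bis(3-methylbut-2-enyl)benzene
Conditions: MOMCl (5 equiv), iPr2NEt (6 equiv), Bu4NI (cat.), CH2Cl2, 0 → 40 °C, Ar
Reagents that add atoms: chloromethyl methyl ether (MOMCl), COCCl
Why: Threefold O-alkylation of the phenols with a hard α-chloro ether under amine base, which favours oxygen over ring carbon; the methoxymethyl ethers survive organolithiums, direct the lithiation of step 9 and ensure that no o-prenylphenol is exposed there.

Step 8
Reactants: 14 methyl 3-hydroxybenzoate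
Product: 15 methyl 3-(triisopropylsilyloxy)benzoate
Conditions: TIPSCl, imidazole, DMF, rt
Reagents that add atoms: chlorotriisopropylsilane (TIPSCl), CC(C)[Si](Cl)(C(C)C)C(C)C
Why: Standard silylation of a phenol; the triisopropylsilyl ether should withstand the aryllithium of step 9 and the dilute acid of step 10 and is removed last by fluoride.

Step 9
Reactants: 13 1,3,5-tris(methoxymethoxy)-2,4-bis(3-methylbut-2-enyl)benzene; 15 methyl 3-(triisopropylsilyloxy)benzoate
Product: 17 [2,4,6-tris(methoxymethoxy)-3,5-bis(3-methylbut-2-enyl)phenyl][3-(triisopropylsilyloxy)phenyl]methanone, via aryllithium 16 (not isolated)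
Conditions: n-BuLi, THF, 0 °C, 1 h; then cannulated into 15, THF, −78 → 0 °C; H2O
Reagents that add atoms: none
Why: Directed ortho-metalation followed by acyl substitution: the only ring hydrogen of 13 lies between two methoxymethoxy groups, whose chelation should make its removal far faster than deprotonation of the benzylic-allylic CH2 groups. The 2,6-dialkoxyaryllithium 16 should add only once to ester 15, because the di-ortho-substituted ketone 17 is too hindered for a second addition by so bulky a nucleophile. No Lewis acid touches the prenyl groups.

Step 10
Reactants: 17 [2,4,6-tris(methoxymethoxy)-3,5-bis(3-methylbut-2-enyl)phenyl][3-(triisopropylsilyloxy)phenyl]methanone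
Product: 18 [3-(triisopropylsilyloxy)phenyl][2,4,6-trihydroxy-3,5-bis(3-methylbut-2-enyl)phenyl]methanone
Conditions: HCl (1 M in MeOH), 40 °C, monitored; NaHCO3 quench
Reagents that add atoms: none
Why: Acid-catalysed acetal exchange with methanol removes the three methoxymethyl groups as dimethoxymethane; the two next to the carbonyl are activated by hydrogen bonding, the conditions are those in routine use for prenylated acylphloroglucinols, and the aryl triisopropylsilyl ether and the alkenes should tolerate brief dilute HCl in methanol.

Step 11
Reactants: 18 [3-(triisopropylsilyloxy)phenyl][2,4,6-trihydroxy-3,5-bis(3-methylbut-2-enyl)phenyl]methanone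
Product: 19 [2,6-dihydroxy-4-methoxy-3,5-bis(3-methylbut-2-enyl)phenyl][3-(triisopropylsilyloxy)phenyl]methanone
Conditions: TMSCHN2 (1.1 equiv), MeOH/toluene (1:3), 0 °C → rt
Reagents that add atoms: trimethylsilyldiazomethane (TMSCHN2), C[Si](C)(C)C=[N+]=[N-]
Why: O-methylation by a diazoalkane begins with proton transfer from the phenol, so the most acidic hydroxyl should react first: the C4 hydroxyl is para to the carbonyl and not hydrogen-bonded, whereas those at C2 and C6 are held in the chelate with the ketone. The neutral medium excludes C-methylation of the ring, and the limited amount of reagent guards against a second methylation.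

Step 12
Reactants: 19 [2,6-dihydroxy-4-methoxy-3,5-bis(3-methylbut-2-enyl)phenyl][3-(triisopropylsilyloxy)phenyl]methanone
Product: 20 [2,6-dihydroxy-4-methoxy-3,5-bis(3-methylbut-2-enyl)phenyl](3-hydroxyphenyl)methanone (CNP0425861.0)
Conditions: TBAF (Bu4NF), AcOH, THF, 0 °C
Reagents that add atoms: none
Why: Fluoride cleavage of an aryl silyl ether, buffered with acetic acid so that the phenoxides of the electron-rich ring are not left free in air; nothing else in 19 reacts with fluoride.

## Compound list

1 | dimethyl 3-oxopentanedioate | COC(=O)CC(=O)CC(=O)OC | starting material
2 | prenyl bromide (1-bromo-3-methylbut-2-ene) | CC(C)=CCBr | starting material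
3 | dimethyl 2-(3-methylbut-2-enyl)-3-oxopentanedioate (racemic) | COC(=O)C(CC=C(C)C)C(=O)CC(=O)OC | intermediate
4 | dimethyl 2,4-bis(3-methylbut-2-enyl)-3-oxopentanedioate (diastereomer mixture) | COC(=O)C(CC=C(C)C)C(=O)C(CC=C(C)C)C(=O)OC | intermediate
5 | 2,4-bis(3-methylbut-2-enyl)-3-oxopentanedioic acid (diastereomer mixture, not isolated) | OC(=O)C(CC=C(C)C)C(=O)C(CC=C(C)C)C(=O)O | intermediate
6 | 2,10-dimethylundeca-2,9-dien-6-one | CC(C)=CCCC(=O)CCC=C(C)C | intermediate
7 | 6,6-dimethoxy-2,10-dimethylundeca-2,9-diene | COC(CCC=C(C)C)(CCC=C(C)C)OC | intermediate
8 | 6-methoxy-2,10-dimethylundeca-2,5,9-triene (E/Z mixture at C5=C6) | COC(CCC=C(C)C)=CCC=C(C)C | intermediate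
9 | malonyl dichloride (propanedioyl dichloride) | O=C(Cl)CC(=O)Cl | starting material
10 | 5-methoxy-9-methyl-4-(3-methylbut-2-enyl)-3-oxodeca-5,8-dienoyl chloride (racemic, E/Z mixture, not isolated) | COC(=CCC=C(C)C)C(CC=C(C)C)C(=O)CC(=O)Cl | intermediate
11 | 2,4-bis(3-methylbut-2-enyl)cyclohexane-1,3,5-trione (diastereomer mixture, not isolated) | O=C1CC(=O)C(CC=C(C)C)C(=O)C1CC=C(C)C | intermediate
12 | 2,4-bis(3-methylbut-2-enyl)benzene-1,3,5-triol | Oc1cc(O)c(CC=C(C)C)c(O)c1CC=C(C)C | intermediate
13 | 1,3,5-tris(methoxymethoxy)-2,4-bis(3-methylbut-2-enyl)benzene | COCOc1cc(OCOC)c(CC=C(C)C)c(OCOC)c1CC=C(C)C | intermediate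
14 | methyl 3-hydroxybenzoate | COC(=O)c1cccc(O)c1 | starting material
15 | methyl 3-(triisopropylsilyloxy)benzoate | COC(=O)c1cccc(O[Si](C(C)C)(C(C)C)C(C)C)c1 | intermediate
16 | [2,4,6-tris(methoxymethoxy)-3,5-bis(3-methylbut-2-enyl)phenyl]lithium (not isolated) | [Li]c1c(OCOC)c(CC=C(C)C)c(OCOC)c(CC=C(C)C)c1OCOC | intermediate
17 | [2,4,6-tris(methoxymethoxy)-3,5-bis(3-methylbut-2-enyl)phenyl][3-(triisopropylsilyloxy)phenyl]methanone | COCOc1c(CC=C(C)C)c(OCOC)c(C(=O)c2cccc(O[Si](C(C)C)(C(C)C)C(C)C)c2)c(OCOC)c1CC=C(C)C | intermediate
18 | [3-(triisopropylsilyloxy)phenyl][2,4,6-trihydroxy-3,5-bis(3-methylbut-2-enyl)phenyl]methanone | Oc1c(CC=C(C)C)c(O)c(C(=O)c2cccc(O[Si](C(C)C)(C(C)C)C(C)C)c2)c(O)c1CC=C(C)C | intermediate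
19 | [2,6-dihydroxy-4-methoxy-3,5-bis(3-methylbut-2-enyl)phenyl][3-(triisopropylsilyloxy)phenyl]methanone | COc1c(CC=C(C)C)c(O)c(C(=O)c2cccc(O[Si](C(C)C)(C(C)C)C(C)C)c2)c(O)c1CC=C(C)C | intermediate
20 | [2,6-dihydroxy-4-methoxy-3,5-bis(3-methylbut-2-enyl)phenyl](3-hydroxyphenyl)methanone | COc1c(CC=C(C)C)c(O)c(C(=O)c2cccc(O)c2)c(O)c1CC=C(C)C | target

## Step count and steps at risk

Total: 12 steps. Longest linear sequence: 11 steps (steps 1–7 and 9–12); step 8 is a one-step side branch.

Step 6 (key step). The first acylation adduct may lose its O-methyl group too early and then close through oxygen to a 4-hydroxy-2-pyrone in place of the second C-acylation. The HCl released may add to the prenyl alkenes or, once phenols appear, promote chroman closure, and excess acid chloride may acylate the product. The fallback gives up the ring synthesis and places the prenyl groups by directed metalation. It sets out from prenyl bromide 2 and commercial benzene-1,3,5-triol F1. F1 is converted into 1,3,5-tris(methoxymethoxy)benzene F2 (MOMCl, iPr2NEt). Lithiation of F2 between two acetal oxygens (n-BuLi, THF, 0 °C) and alkylation with 2 gives 1,3,5-tris(methoxymethoxy)-2-(3-methylbut-2-enyl)benzene F3. A second lithiation at one of the two equivalent remaining positions and alkylation with 2 gives 13, where the route is rejoined with 12 bypassed.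

Step 11. Methylation may not stop at one group, or may lose its preference for the C4 hydroxyl because that oxygen sits between two prenyl groups, so that the C2 and C6 hydroxyls are alkylated as well. The fallback fixes the methyl group before the ketone exists and sets out from 12. Controlled bis-methoxymethylation at the two less hindered hydroxyls (those flanking the ring CH) gives 3,5-bis(methoxymethoxy)-2,6-bis(3-methylbut-2-enyl)phenol F4. Methylation of the one remaining hydroxyl (MeI, K2CO3, acetone) gives 3-methoxy-1,5-bis(methoxymethoxy)-2,4-bis(3-methylbut-2-enyl)benzene F5. Lithiation between the two acetal oxygens and acylation with 15, as in step 9, gives [4-methoxy-2,6-bis(methoxymethoxy)-3,5-bis(3-methylbut-2-enyl)phenyl][3-(triisopropylsilyloxy)phenyl]methanone F6. Mild acid exchange in methanol then removes the two chelation-activated acetals and returns the route at 19.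

Step 10. Once the phenols are set free, the acid may cyclise an o-prenylphenol onto its alkene or add methanol or HCl across it, and the silyl ether may be partly lost. The fallback changes the protecting group to one removed by fluoride and sets out from 12. SEMCl and iPr2NEt give 1,3,5-tris{[2-(trimethylsilyl)ethoxy]methoxy}-2,4-bis(3-methylbut-2-enyl)benzene F7. Lithiation and acylation with 15 give [2,4,6-tris{[2-(trimethylsilyl)ethoxy]methoxy}-3,5-bis(3-methylbut-2-enyl)phenyl][3-(triisopropylsilyloxy)phenyl]methanone F8. Fluoride (Bu4NF, DMPU, 60 °C) removes the three acetals and the silyl ether without acid and gives (3-hydroxyphenyl)[2,4,6-trihydroxy-3,5-bis(3-methylbut-2-enyl)phenyl]methanone F9. One equivalent of TMSCHN2 then methylates the most acidic hydroxyl and returns the route at 20. The cost is that the methylation must distinguish the C4 hydroxyl from the ring B phenol by acidity alone.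

Step 9. Lithiation may be incomplete or diverted to a benzylic-allylic CH2 group, the hindered aryllithium may add sluggishly to the ester, or a second addition may give a tertiary alcohol. The fallback changes the oxidation level of the electrophile and sets out from 13. Commercial 3-hydroxybenzaldehyde F10 is silylated (TIPSCl, imidazole) to 3-(triisopropylsilyloxy)benzaldehyde F11. Addition of aryllithium 16 to F11 gives racemic [2,4,6-tris(methoxymethoxy)-3,5-bis(3-methylbut-2-enyl)phenyl][3-(triisopropylsilyloxy)phenyl]methanol F12, which cannot over-add. Oxidation with Dess–Martin periodinane (NaHCO3-buffered, CH2Cl2) returns the route at 17.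

## Further compounds

F1 | step 6 | benzene-1,3,5-triol | Oc1cc(O)cc(O)c1
F2 | step 6 | 1,3,5-tris(methoxymethoxy)benzene | COCOc1cc(OCOC)cc(OCOC)c1
F3 | step 6 | 1,3,5-tris(methoxymethoxy)-2-(3-methylbut-2-enyl)benzene | COCOc1cc(OCOC)c(CC=C(C)C)c(OCOC)c1
F4 | step 11 | 3,5-bis(methoxymethoxy)-2,6-bis(3-methylbut-2-enyl)phenol | COCOc1cc(OCOC)c(CC=C(C)C)c(O)c1CC=C(C)C
F5 | step 11 | 3-methoxy-1,5-bis(methoxymethoxy)-2,4-bis(3-methylbut-2-enyl)benzene | COCOc1cc(OCOC)c(CC=C(C)C)c(OC)c1CC=C(C)C
F6 | step 11 | [4-methoxy-2,6-bis(methoxymethoxy)-3,5-bis(3-methylbut-2-enyl)phenyl][3-(triisopropylsilyloxy)phenyl]methanone | COCOc1c(CC=C(C)C)c(OC)c(CC=C(C)C)c(OCOC)c1C(=O)c1cccc(O[Si](C(C)C)(C(C)C)C(C)C)c1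
F7 | step 10 | 1,3,5-tris{[2-(trimethylsilyl)ethoxy]methoxy}-2,4-bis(3-methylbut-2-enyl)benzene | C[Si](C)(C)CCOCOc1cc(OCOCC[Si](C)(C)C)c(CC=C(C)C)c(OCOCC[Si](C)(C)C)c1CC=C(C)C
F8 | step 10 | [2,4,6-tris{[2-(trimethylsilyl)ethoxy]methoxy}-3,5-bis(3-methylbut-2-enyl)phenyl][3-(triisopropylsilyloxy)phenyl]methanone | C[Si](C)(C)CCOCOc1c(CC=C(C)C)c(OCOCC[Si](C)(C)C)c(C(=O)c2cccc(O[Si](C(C)C)(C(C)C)C(C)C)c2)c(OCOCC[Si](C)(C)C)c1CC=C(C)C
F9 | step 10 | (3-hydroxyphenyl)[2,4,6-trihydroxy-3,5-bis(3-methylbut-2-enyl)phenyl]methanone | Oc1c(CC=C(C)C)c(O)c(C(=O)c2cccc(O)c2)c(O)c1CC=C(C)C
F10 | step 9 | 3-hydroxybenzaldehyde | O=Cc1cccc(O)c1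
F11 | step 9 | 3-(triisopropylsilyloxy)benzaldehyde | O=Cc1cccc(O[Si](C(C)C)(C(C)C)C(C)C)c1
F12 | step 9 | [2,4,6-tris(methoxymethoxy)-3,5-bis(3-methylbut-2-enyl)phenyl][3-(triisopropylsilyloxy)phenyl]methanol (racemic) | COCOc1c(CC=C(C)C)c(OCOC)c(C(O)c2cccc(O[Si](C(C)C)(C(C)C)C(C)C)c2)c(OCOC)c1CC=C(C)C
A1 | alternative 1 | [3-(benzyloxy)phenyl](2-hydroxy-4,6-dimethoxyphenyl)methanone | COc1cc(O)c(C(=O)c2cccc(OCc3ccccc3)c2)c(OC)c1
A2 | alternative 1 | 3,5-dimethoxy-2-(trimethylsilyl)phenyl trifluoromethanesulfonate | COc1cc(OC)c([Si](C)(C)C)c(OS(=O)(=O)C(F)(F)F)c1
A3 | alternative 1 | 3-(benzyloxy)benzoic acid | OC(=O)c1cccc(OCc2ccccc2)c1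
A4 | alternative 2 | [3-(tert-butyldimethylsilyloxy)phenyl][2,6-dihydroxy-4-methoxy-3,5-bis(3-methylbut-2-enyl)phenyl]methanone | COc1c(CC=C(C)C)c(O)c(C(=O)c2cccc(O[Si](C)(C)C(C)(C)C)c2)c(O)c1CC=C(C)C
A5 | alternative 2 | [3-(tert-butyldimethylsilyloxy)phenyl]{2,6-dihydroxy-4-methoxy-3,5-bis[(trimethylammonio)methyl]phenyl}methanone diiodide | COc1c(C[N+](C)(C)C)c(O)c(C(=O)c2cccc(O[Si](C)(C)C(C)(C)C)c2)c(O)c1C[N+](C)(C)C.[I-].[I-]
A6 | alternative 2 | 2-methylprop-1-enylmagnesium bromide | CC(C)=C[Mg]Br
A7 | alternative 3 | 3-ethoxy-2,6-bis(3-methylbut-2-enyl)-5-(triisopropylsilyloxy)phenol | CCOc1cc(O[Si](C(C)C)(C(C)C)C(C)C)c(CC=C(C)C)c(O)c1CC=C(C)C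
A8 | alternative 3 | 3-ethoxy-4-(3-methylbut-2-enyl)cyclobut-2-en-1-one (racemic) | CCOC1=CC(=O)C1CC=C(C)C
A9 | alternative 3 | triisopropyl[(5-methylhex-4-en-1-yn-1-yl)oxy]silane | CC(C)=CCC#CO[Si](C(C)C)(C(C)C)C(C)C
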